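## Retrosynthetic overview

1. Pilosanol B is (+)-catechin (2R,3S) carrying an acylphloroglucinol-CH2 group at C8; the last disconnection is C8–CH2, made by trapping an o-quinone methide with unprotected (+)-catechin.
2. The o-quinone methide comes from benzylic sulfide **10**. Its aryl–CH2 bond (the bridging carbon) is made by a [2,3]-sigmatropic rearrangement of an aryloxysulfonium ylide on acylphloroglucinol **8**.
3. **8** comes from ketone **3** by tosylate protection, O-methylation and detosylation; **3** is the Friedel–Crafts product of 2-methylphloroglucinol and isobutyryl chloride.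
4. No ring is constructed: the flavan ring system with both stereocentres is bought as (+)-catechin, and the fourth ring as 2-methylphloroglucinol.

Assumption: 2-methylphloroglucinol (2,4,6-trihydroxytoluene) and (+)-catechin are treated as commercial.

## Route

**Step 1**
- Reactants: **1** 2-methylbenzene-1,3,5-triol; **2** 2-methylpropanoyl chloride
- Product: **3** 1-(2,4,6-trihydroxy-3-methylphenyl)-2-methylpropan-1-one
- Conditions: AlCl3 (4 equiv), PhNO2/CH2Cl2, 0 → 45 °C; aq. HCl
- Reagents that add atoms: isobutyryl chloride (**2**), CC(C)C(Cl)=O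
- Why: Friedel–Crafts C-acylation of a phloroglucinol; the two free ring positions of **1** are equivalent, so one regioisomer forms, and the new ketone deactivates the ring to a second acylation.

**Step 2**
- Reactants: **3**; **4** p-toluenesulfonyl chloride
- Product: **5** 1-[2-hydroxy-3-methyl-4,6-bis(tosyloxy)phenyl]-2-methylpropan-1-one (the OH between the acyl group and the C-methyl stays free)
- Conditions: TsCl (2.1 equiv), K2CO3, acetone, rt → reflux
- Reagents that add atoms: TsCl (**4**), Cc1ccc(cc1)S(Cl)(=O)=O
- Why: Selective O-sulfonylation; the para-OH (most acidic) and the less hindered ortho-OH react, while the ortho-OH wedged between the acyl and C-methyl groups stays hydrogen-bonded to the carbonyl.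

**Step 3**
- Reactants: **5**; **6** iodomethane
- Product: **7** 1-[2-methoxy-3-methyl-4,6-bis(tosyloxy)phenyl]-2-methylpropan-1-one
- Conditions: MeI (3 equiv), Cs2CO3, DMF, 40 °C
- Reagents that add atoms: MeI (**6**), CI
- Why: Williamson O-methylation of the only free phenol; carbonate does not enolise the ketone and aryl tosylates are inert to it.

**Step 4**
- Reactants: **7**
- Product: **8** 1-(4,6-dihydroxy-2-methoxy-3-methylphenyl)-2-methylpropan-1-one
- Conditions: KOH, MeOH/H2O, reflux; then aq. HCl
- Reagents that add atoms: none
- Why: Hydroxide cleaves the S–O bonds of the aryl sulfonates (activated by the ortho/para ketone) and leaves the aryl methyl ether and ketone untouched (sulfonate ester hydrolysis).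

**Step 5**
- Reactants: **8**; **9** dimethyl sulfide
- Product: **10** 1-[2,4-dihydroxy-6-methoxy-5-methyl-3-(methylsulfanylmethyl)phenyl]-2-methylpropan-1-one (CH2SMe on the ring carbon between the two OH groups)
- Conditions: Me2S, NCS, CH2Cl2, −25 °C; then **8**; then Et3N, −25 °C → rt
- Reagents that add atoms: dimethyl sulfide (**9**), CSC
- Why: Gassman ortho-alkylation; the aryloxysulfonium salt is deprotonated to the S-ylide, which undergoes a [2,3]-sigmatropic (Sommelet–Hauser-type) shift to the only unsubstituted ring carbon, and tautomerisation restores the arene.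

**Step 6**
- Reactants: **10**; **11** (+)-catechin, (2R,3S)-2-(3,4-dihydroxyphenyl)chromane-3,5,7-triol
- Product: **12** pilosanol B, 1-[3-{[(2R,3S)-2-(3,4-dihydroxyphenyl)-3,5,7-trihydroxychroman-8-yl]methyl}-2,4-dihydroxy-6-methoxy-5-methylphenyl]-2-methylpropan-1-one
- Conditions: MeOTf (1.05 equiv), CH2Cl2, 0 °C; then **11** (4 equiv), NaHCO3, degassed acetone, 0 → 40 °C, Ar; RP-18 / Sephadex LH-20
- Reagents that add atoms: none (the methyl from MeOTf leaves as Me2S)
- Why: S-methylation gives a sulfonium that eliminates Me2S to the o-quinone methide, which the phloroglucinol-type A-ring of catechin traps at C8 (vinylogous Michael / Friedel–Crafts alkylation). No stereocentre is touched, so the (2R,3S) configuration is that of the purchased catechin; the C6 isomer and bis-adducts are removed chromatographically.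

## Compound list

1 | 2-methylbenzene-1,3,5-triol (2-methylphloroglucinol) | Cc1c(O)cc(O)cc1O | starting material
2 | 2-methylpropanoyl chloride | CC(C)C(Cl)=O | starting material
3 | 1-(2,4,6-trihydroxy-3-methylphenyl)-2-methylpropan-1-one | CC(C)C(=O)c1c(O)c(C)c(O)cc1O | intermediate
4 | p-toluenesulfonyl chloride | Cc1ccc(cc1)S(Cl)(=O)=O | starting material (reagent)
5 | 1-[2-hydroxy-3-methyl-4,6-bis(tosyloxy)phenyl]-2-methylpropan-1-one | CC(C)C(=O)c1c(O)c(C)c(OS(=O)(=O)c2ccc(C)cc2)cc1OS(=O)(=O)c1ccc(C)cc1 | intermediate
6 | iodomethane | CI | starting material (reagent)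
7 | 1-[2-methoxy-3-methyl-4,6-bis(tosyloxy)phenyl]-2-methylpropan-1-one | CC(C)C(=O)c1c(OC)c(C)c(OS(=O)(=O)c2ccc(C)cc2)cc1OS(=O)(=O)c1ccc(C)cc1 | intermediate
8 | 1-(4,6-dihydroxy-2-methoxy-3-methylphenyl)-2-methylpropan-1-one | CC(C)C(=O)c1c(OC)c(C)c(O)cc1O | intermediate
9 | dimethyl sulfide | CSC | starting material (reagent)
10 | 1-[2,4-dihydroxy-6-methoxy-5-methyl-3-(methylsulfanylmethyl)phenyl]-2-methylpropan-1-one | CC(C)C(=O)c1c(OC)c(C)c(O)c(CSC)c1O | intermediate
11 | (+)-catechin, (2R,3S) | Oc1cc(O)c2c(c1)O[C@H](c1ccc(O)c(O)c1)[C@@H](O)C2 | starting material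
12 | pilosanol B | COc1c(C)c(O)c(Cc2c(O)cc(O)c3c2O[C@H](c2ccc(O)c(O)c2)[C@@H](O)C3)c(O)c1C(=O)C(C)C | target

## Totals

Total steps: 6. Longest linear sequence: 6 (1 → 3 → 5 → 7 → 8 → 10 → 12); catechin enters in the last step.

## Steps most likely to fail

1. **Step 6 (C8 vs C6 selectivity, bis-alkylation).** C8 is expected to be favoured only modestly with free catechin. Fallback: use 5,7,3′,4′-tetra-O-benzyl-(+)-catechin (BnBr, K2CO3 on **11**), which is alkylated only at C8 by benzylic cations (BF3·OEt2 or HFIP), then remove the benzyl groups with H2, Pd(OH)2/C. This trades two extra steps for protecting-group-enforced regiocontrol.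
2. **Step 5 (O- vs C-sulfenylation, MTM ether or dienone by-products on an electron-rich acylphloroglucinol).** Fallback: install the bridging carbon by Mannich aminomethylation of **8** (CH2O, Me2NH or morpholine) at the same carbon and use the o-hydroxybenzylamine as a thermal o-quinone methide precursor with catechin.
3. **Step 2 (which ortho-OH is tosylated second).** Fallback: a formyl-blocking sequence with unambiguous regiochemistry. Vilsmeier formylation of **1**, methylation of the only non-chelated OH (para to CHO), then Friedel–Crafts isobutyrylation at the last free carbon. The CHO is then either removed (Rh-catalysed decarbonylation) to give **8**, or reduced to CH2OH and used directly as the o-quinone methide precursor.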